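**Plan**

1. Retrosynthesis: the nine O–CH3 bonds of a permethylated precursor are cut first, then the ring B–O–ring C diaryl ether (giving biphenyldiol 12 and the A–B aryl iodide 18), then the ring A–O–ring B ether. Last, in each of rings C and D, the bond between the biaryl carbon and one neighbouring C–OH carbon is cut, which leads to an ethane-bridged bis-pyrone and, through its CH2–CH2 bond, to two molecules of triacetic acid lactone.
2. Forward: lactone 1 is O-benzylated and dimerised through its methyl group (steps 1–2), rings C and D arise together in step 3, and methylation and hydrogenolysis free the two para oxygens (steps 4–5). Rings A and B are bought as arenes, joined and armed with iodine (steps 6–8); the fragments are united by CuI-catalysed etherification (step 9) and all methyl ethers are removed (step 10).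
3. Enabling feature (rings lettered A to D along the SMILES string): rings C and D form a 2,2',4,4',6,6'-hexaoxygenated biphenyl in which each ring carries oxygen on C2, C4 and C6. Each ring is therefore a folded triacetate chain whose methyl-terminus carbon is the biaryl carbon C1, so the hindered C1–C1' bond can be laid down as a CH2–CH2 bond before either ring exists.
4. Stereochemistry: the target has no stereocentre, and each ring of the biaryl axis carries two identical ortho substituents, so nothing has to be controlled.

Key step: step 3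

Assumption: NaOCH2Ph (1.0 M in benzyl alcohol), 1-iodo-3,5-dimethoxybenzene and 2,4,6-trimethoxyphenol are purchased. The iodine of the A–B fragment is placed through a bromine installed before ring A is attached, because electrophilic iodination of a finished A–B ether would attack the trimethoxyphenyl ring A first.

**Route**

Step 1
Reactants: 1 triacetic acid lactone (4-hydroxy-6-methyl-2H-pyran-2-one); 2 benzyl bromide
Product: 3 4-(benzyloxy)-6-methyl-2H-pyran-2-one
Conditions: BnBr (1.1 equiv), K2CO3, DMF, 60 °C
Reagents that add atoms: benzyl bromide 2, BrCc1ccccc1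
Why: Williamson O-alkylation of the acidic vinylogous-acid OH of the 4-hydroxy-2-pyrone, whose potassium salt in DMF should react mainly at oxygen, with any C3-benzylated by-product removed by chromatography.

Step 2
Reactants: 3 4-(benzyloxy)-6-methyl-2H-pyran-2-one (two molecules)
Product: 6 6,6'-(ethane-1,2-diyl)bis[4-(benzyloxy)-2H-pyran-2-one], via lithium dienolate 4 (not isolated), via iodomethyl pyrone 5 (not isolated)
Conditions: LiN(SiMe3)2 (1.05 equiv), THF, −78 °C; I2 (0.5 equiv), −78 °C → rt
Reagents that add atoms: none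
Why: Iodine-mediated oxidative homocoupling of a stabilised carbanion, in which LiN(SiMe3)2 deprotonates the 6-methyl group to dienolate 4, half of which is iodinated at the exocyclic carbon to 5 and then displaced by the remaining 4, both events taking place at the exocyclic carbon because only there is the pyrone conjugation restored.

Step 3
Reactants: 6 6,6'-(ethane-1,2-diyl)bis[4-(benzyloxy)-2H-pyran-2-one]
Product: 10 4,4'-bis(benzyloxy)biphenyl-2,2',6,6'-tetraol, via keto enoate 7 (not isolated), via arylmethyl pyrone 8 (not isolated), via keto enoate 9 (not isolated)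
Conditions: NaOCH2Ph (1.0 M in PhCH2OH, 6 equiv), toluene, 110 °C, Ar; then 1 M HCl, 0 °C
Reagents that add atoms: none
Why: Proposed new method: benzyloxide should add to the lactone carbonyl of one pyrone ring of 6 and open it to keto enoate 7, in which the benzyl ester and the ketone-bearing CH2 stay on the same side of the C2=C3 bond (2E) as they were in the ring; the ketone enolises toward the bridge CH2, this carbon acylates onto the ester carbonyl in a 6-(enolendo)-exo-trig Claisen closure, and loss of benzyloxide with enolisation gives the 4-benzyloxy-2,6-dihydroxyphenyl ring of 8 (the later ring C). The same sequence on the second pyrone passes through keto enoate 9, whose nucleophilic carbon is now benzylic and more acidic, and closes ring D in the same 6-(enolendo)-exo-trig mode, so that each new C–C bond joins a bridge carbon (the future biaryl carbon) to a former lactone carbonyl carbon (a future ortho C–OH) and the CH2–CH2 bond becomes the tetra-ortho-oxygenated biaryl bond without any aryl–aryl coupling. The closest known reaction type is the alkoxide-induced isomerisation of a single 4-alkoxy-6-alkyl-2-pyrone, or of a 3,5-dioxoalkanoate, to a phloroglucinol monoether by intramolecular Claisen condensation; its twofold use across an ethane bridge is what is new. No stereocentre is formed. The step needs C-acylation at the bridge carbon to win over re-lactonisation, over five-membered aldol closure between 1,4-related ketones and over hemiketal formation by the first phenoxide; the cis geometry inherited from the ring holds the ester within reach, reversible lactone opening keeps the doubly opened 1,4-diketone scarce, benzyloxide matches both the ester and the enol ether so that any exchange is degenerate, and only the Claisen path ends in irreversible aromatisation to a phenoxide.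

Step 4
Reactants: 10 4,4'-bis(benzyloxy)biphenyl-2,2',6,6'-tetraol
Product: 11 4,4'-bis(benzyloxy)-2,2',6,6'-tetramethoxybiphenyl
Conditions: MeI (6 equiv), K2CO3, DMF, rt, Ar
Reagents that add atoms: iodomethane, CI
Why: Williamson O-methylation of the four phenols, run on the crude air-sensitive tetraol under argon, with the benzyl ethers inert.

Step 5
Reactants: 11 4,4'-bis(benzyloxy)-2,2',6,6'-tetramethoxybiphenyl
Product: 12 2,2',6,6'-tetramethoxybiphenyl-4,4'-diol
Conditions: H2 (1 atm), 10% Pd/C, EtOAc–MeOH, rt
Reagents that add atoms: none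
Why: Hydrogenolysis of the two benzyl aryl ethers over Pd/C should free only the two para oxygens and leave the methyl ethers and the biaryl untouched.

Step 6
Reactants: 13 1-iodo-3,5-dimethoxybenzene
Product: 14 2-bromo-1-iodo-3,5-dimethoxybenzene
Conditions: NBS (1.0 equiv), MeCN, 0 °C → rt
Reagents that add atoms: N-bromosuccinimide, O=C1CCC(=O)N1Br
Why: Electrophilic aromatic bromination, which in 3,5-dimethoxyaryl compounds prefers C2 (para to one methoxy group, ortho to the other) over C4 between the two methoxy groups, as in the bromination of 3,5-dimethoxybenzaldehyde, and so fixes the 1,2,3,5-oxygenation pattern of ring B.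

Step 7
Reactants: 14 2-bromo-1-iodo-3,5-dimethoxybenzene; 15 2,4,6-trimethoxyphenol
Product: 16 2-bromo-1,5-dimethoxy-3-(2,4,6-trimethoxyphenoxy)benzene
Conditions: CuI (10 mol%), picolinic acid (20 mol%), K3PO4, DMSO, 90 °C, Ar
Reagents that add atoms: none
Why: Ullmann-type diaryl ether synthesis that is chemoselective for the C–I bond over the C–Br bond, so the ring A oxygen should end up on the carbon flanked by bromine and hydrogen.

Step 8
Reactants: 16 2-bromo-1,5-dimethoxy-3-(2,4,6-trimethoxyphenoxy)benzene
Product: 18 2-iodo-1,5-dimethoxy-3-(2,4,6-trimethoxyphenoxy)benzene, via aryllithium 17 (not isolated)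
Conditions: n-BuLi (1.05 equiv), THF, −78 °C; I2 (1.1 equiv), −78 °C; aq. Na2S2O3
Reagents that add atoms: iodine, II
Why: Bromine–lithium exchange followed by iodinolysis of aryllithium 17 should turn the hindered bromide into the iodide needed for copper catalysis at a defined position, without an electrophilic iodination that ring A would not tolerate.

Step 9
Reactants: 12 2,2',6,6'-tetramethoxybiphenyl-4,4'-diol; 18 2-iodo-1,5-dimethoxy-3-(2,4,6-trimethoxyphenoxy)benzene
Product: 19 4'-[2,4-dimethoxy-6-(2,4,6-trimethoxyphenoxy)phenoxy]-2,2',6,6'-tetramethoxybiphenyl-4-ol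
Conditions: 12 (3 equiv), CuI (20 mol%), picolinic acid (40 mol%), K3PO4, DMSO, 100 °C, Ar
Reagents that add atoms: none
Why: Ullmann-type diaryl ether synthesis between an unhindered phenoxide and a di-ortho-substituted aryl iodide under a CuI/picolinic acid system suited to hindered partners, with an excess of the symmetric diol 12 favouring mono-arylation and being recovered.

Step 10
Reactants: 19 4'-[2,4-dimethoxy-6-(2,4,6-trimethoxyphenoxy)phenoxy]-2,2',6,6'-tetramethoxybiphenyl-4-ol
Product: 20 4'-[2,4-dihydroxy-6-(2,4,6-trihydroxyphenoxy)phenoxy]biphenyl-2,2',4,6,6'-pentol (CNP0352577.0)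
Conditions: BBr3 (1 M in CH2Cl2, 20 equiv), CH2Cl2, −78 °C → rt; then ice-water
Reagents that add atoms: none
Why: Lewis-acid cleavage of the nine aryl methyl ethers by BBr3, to which diaryl ether and biaryl bonds are inert, should give the free polyphenol after hydrolysis of the borate esters.

**Compound list**

1 | triacetic acid lactone (4-hydroxy-6-methyl-2H-pyran-2-one) | CC1=CC(O)=CC(=O)O1 | starting material
2 | benzyl bromide | BrCc1ccccc1 | starting material
3 | 4-(benzyloxy)-6-methyl-2H-pyran-2-one | CC1=CC(OCc2ccccc2)=CC(=O)O1 | intermediate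
4 | lithium dienolate of 3 (lithium 4-(benzyloxy)-6-methylidene-6H-pyran-2-olate) | C=C1C=C(OCc2ccccc2)C=C(O[Li])O1 | intermediate
5 | 4-(benzyloxy)-6-(iodomethyl)-2H-pyran-2-one | ICC1=CC(OCc2ccccc2)=CC(=O)O1 | intermediate
6 | 6,6'-(ethane-1,2-diyl)bis[4-(benzyloxy)-2H-pyran-2-one] | O=C1C=C(OCc2ccccc2)C=C(CCC2=CC(OCc3ccccc3)=CC(=O)O2)O1 | intermediate
7 | benzyl (2E)-3-(benzyloxy)-7-[4-(benzyloxy)-2-oxo-2H-pyran-6-yl]-5-oxohept-2-enoate | O=C(OCc1ccccc1)/C=C(OCc1ccccc1)\CC(=O)CCC1=CC(OCc2ccccc2)=CC(=O)O1 | intermediate
8 | 4-(benzyloxy)-6-{[4-(benzyloxy)-2,6-dihydroxyphenyl]methyl}-2H-pyran-2-one | O=C1C=C(OCc2ccccc2)C=C(Cc2c(O)cc(OCc3ccccc3)cc2O)O1 | intermediate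
9 | benzyl (2E)-3-(benzyloxy)-6-[4-(benzyloxy)-2,6-dihydroxyphenyl]-5-oxohex-2-enoate | O=C(OCc1ccccc1)/C=C(OCc1ccccc1)\CC(=O)Cc1c(O)cc(OCc2ccccc2)cc1O | intermediate
10 | 4,4'-bis(benzyloxy)biphenyl-2,2',6,6'-tetraol | Oc1cc(OCc2ccccc2)cc(O)c1-c1c(O)cc(OCc2ccccc2)cc1O | intermediate
11 | 4,4'-bis(benzyloxy)-2,2',6,6'-tetramethoxybiphenyl | COc1cc(OCc2ccccc2)cc(OC)c1-c1c(OC)cc(OCc2ccccc2)cc1OC | intermediate
12 | 2,2',6,6'-tetramethoxybiphenyl-4,4'-diol | COc1cc(O)cc(OC)c1-c1c(OC)cc(O)cc1OC | intermediate
13 | 1-iodo-3,5-dimethoxybenzene | COc1cc(I)cc(OC)c1 | starting material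
14 | 2-bromo-1-iodo-3,5-dimethoxybenzene | COc1cc(I)c(Br)c(OC)c1 | intermediate
15 | 2,4,6-trimethoxyphenol | COc1cc(OC)c(O)c(OC)c1 | starting material
16 | 2-bromo-1,5-dimethoxy-3-(2,4,6-trimethoxyphenoxy)benzene | COc1cc(Oc2c(OC)cc(OC)cc2OC)c(Br)c(OC)c1 | intermediate
17 | [2,4-dimethoxy-6-(2,4,6-trimethoxyphenoxy)phenyl]lithium | COc1cc(Oc2c(OC)cc(OC)cc2OC)c([Li])c(OC)c1 | intermediate
18 | 2-iodo-1,5-dimethoxy-3-(2,4,6-trimethoxyphenoxy)benzene | COc1cc(Oc2c(OC)cc(OC)cc2OC)c(I)c(OC)c1 | intermediate
19 | 4'-[2,4-dimethoxy-6-(2,4,6-trimethoxyphenoxy)phenoxy]-2,2',6,6'-tetramethoxybiphenyl-4-ol | COc1cc(O)cc(OC)c1-c1c(OC)cc(Oc2c(OC)cc(OC)cc2Oc2c(OC)cc(OC)cc2OC)cc1OC | intermediate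
20 | 4'-[2,4-dihydroxy-6-(2,4,6-trihydroxyphenoxy)phenoxy]biphenyl-2,2',4,6,6'-pentol | Oc1cc(O)c(Oc2cc(O)cc(O)c2Oc2cc(O)c(-c3c(O)cc(O)cc3O)c(O)c2)c(O)c1 | target

**Step count and risks**

Total steps: 10. Longest linear sequence: 7 steps (1, 2, 3, 4, 5, 9, 10, from triacetic acid lactone); the A–B branch (6, 7, 8) is three steps.

Steps most likely to fail:

Step 3. After lactone opening the chain may return to the pyrone, close a five-membered aldol between the two ketones of a doubly opened molecule, or form a benzofuran-type hemiketal after the first ring has formed, so that one or both Claisen closures do not occur. The fallback uses known chemistry and gives up the pyrone fold. It sets out from benzyl bromide 2, which O-benzylates purchased 4-bromo-3,5-dimethoxyphenol (K2CO3, DMF) to give 5-(benzyloxy)-2-bromo-1,3-dimethoxybenzene F1. Bromine–lithium exchange (n-BuLi, THF, −78 °C) gives [4-(benzyloxy)-2,6-dimethoxyphenyl]lithium F2, and its oxidative homocoupling with anhydrous FeCl3, the way 2,2',6,6'-tetramethoxybiphenyl is made from 2,6-dimethoxyphenyllithium, should give compound 11. The route is rejoined there, with steps 5, 9 and 10 unchanged.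

Step 2. Proton transfer between dienolate 4 and the acidic CH2 groups of iodide 5 or of product 6 may lead to iodination without coupling, olefin formation or over-oxidation. The fallback separates halogenation from C–C bond formation. It sets out from compound 3: Wohl–Ziegler bromination (NBS, AIBN, PhCF3, 80 °C) gives 4-(benzyloxy)-6-(bromomethyl)-2H-pyran-2-one F3, which is isolated and added to one equivalent of dienolate 4 (from 3 and LiN(SiMe3)2, THF, −78 °C). C-alkylation at the exocyclic carbon, as known for lithiated 4-alkoxy-6-methyl-2-pyrones with reactive halides, comes back to the route at compound 6.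

Step 9. C–O bond formation at the iodide shielded by a methoxy group and the bulky aryloxy group may be slow, so that proto-deiodination of 18 and double arylation of 12 take over. The fallback attaches ring B first in a small, activated form and ring A last. It sets out from diol 12, which is coupled (CuI, picolinic acid, K3PO4, DMSO) with purchased 2-bromo-3,5-dimethoxybenzaldehyde, whose ortho-formyl group activates the halide, to give 2-[(4'-hydroxy-2,2',6,6'-tetramethoxybiphenyl-4-yl)oxy]-3,5-dimethoxybenzaldehyde F4. MeI/K2CO3 caps the remaining phenol as 3,5-dimethoxy-2-[(2,2',4',6,6'-pentamethoxybiphenyl-4-yl)oxy]benzaldehyde F5. Baeyer–Villiger (Dakin-type) oxidation with mCPBA in CH2Cl2 gives 3,5-dimethoxy-2-[(2,2',4',6,6'-pentamethoxybiphenyl-4-yl)oxy]phenyl formate F6, and K2CO3/MeOH releases 3,5-dimethoxy-2-[(2,2',4',6,6'-pentamethoxybiphenyl-4-yl)oxy]phenol F7. Ullmann coupling of F7 with purchased 2-iodo-1,3,5-trimethoxybenzene gives 4-[2,4-dimethoxy-6-(2,4,6-trimethoxyphenoxy)phenoxy]-2,2',4',6,6'-pentamethoxybiphenyl F8, and BBr3 under the conditions of step 10 comes back to the route at target 20.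

**Further compounds**

F1 | step 3 | 5-(benzyloxy)-2-bromo-1,3-dimethoxybenzene | COc1cc(OCc2ccccc2)cc(OC)c1Br
F2 | step 3 | [4-(benzyloxy)-2,6-dimethoxyphenyl]lithium | COc1cc(OCc2ccccc2)cc(OC)c1[Li]
F3 | step 2 | 4-(benzyloxy)-6-(bromomethyl)-2H-pyran-2-one | BrCC1=CC(OCc2ccccc2)=CC(=O)O1
F4 | step 9 | 2-[(4'-hydroxy-2,2',6,6'-tetramethoxybiphenyl-4-yl)oxy]-3,5-dimethoxybenzaldehyde | COc1cc(O)cc(OC)c1-c1c(OC)cc(Oc2c(C=O)cc(OC)cc2OC)cc1OC
F5 | step 9 | 3,5-dimethoxy-2-[(2,2',4',6,6'-pentamethoxybiphenyl-4-yl)oxy]benzaldehyde | COc1cc(OC)cc(OC)c1-c1c(OC)cc(Oc2c(C=O)cc(OC)cc2OC)cc1OC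
F6 | step 9 | 3,5-dimethoxy-2-[(2,2',4',6,6'-pentamethoxybiphenyl-4-yl)oxy]phenyl formate | COc1cc(OC)cc(OC)c1-c1c(OC)cc(Oc2c(OC=O)cc(OC)cc2OC)cc1OC
F7 | step 9 | 3,5-dimethoxy-2-[(2,2',4',6,6'-pentamethoxybiphenyl-4-yl)oxy]phenol | COc1cc(OC)cc(OC)c1-c1c(OC)cc(Oc2c(O)cc(OC)cc2OC)cc1OC
F8 | step 9 | 4-[2,4-dimethoxy-6-(2,4,6-trimethoxyphenoxy)phenoxy]-2,2',4',6,6'-pentamethoxybiphenyl | COc1cc(OC)cc(OC)c1-c1c(OC)cc(Oc2c(OC)cc(OC)cc2Oc2c(OC)cc(OC)cc2OC)cc1OC
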